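A direct plan would open the Darzens glycidate A1 (methyl trans-3-(2,5-dimethoxyphenyl)oxirane-2-carboxylate) at its benzylic carbon with 2,3,4,5-tetramethoxyphenol A2, then O-methylate and saponify to the erythro acid A3.
It would close ring C by Friedel–Crafts acylation to the trans-3-methoxyflavanone A4, dehydrogenate to the heptamethoxyflavone A5 and free O5 by chelation-directed demethylation.
Its weakest steps would be:
- The Friedel–Crafts closure of C4–C4a: the acylium ion carries an α-methoxy group (loss of CO) and a β benzylic aryloxy group (ionisation, β-elimination).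
- The stretch that sets C2 and C3 (glycidate, SN2 opening, O-methylation, hydrolysis): two stereocentres would be controlled over four operations only to be erased by the dehydrogenation, and phenol A2 needs a run-up of its own.
- The final demethylation: the 5-hydroxyl would appear only by removing one of seven methyl ethers from the finished skeleton.

**Retrosynthetic overview**
Ring A is not taken from an arene: C5, C6, C7 and C8, its four contiguous oxygen-bearing carbons, are the four ring carbons of dimethyl squarate, and C4a/C8a are C5/C6 of a 4-pyranone that already is ring C, with ring B on C2 and the methoxy group on C3.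
Key disconnections: C4a–C5 (6π-electrocyclisation of a vinylketene) and C8–C8a (1,2-addition of the 6-lithiopyranone to the squarate); C2–C1' by Suzuki coupling on a 2-bromopyranone.
Ring order: B (bought), C (bought as 3-hydroxy-4-pyranone), A last, in the final step.
The ketene carbon becomes C5 with its free hydroxyl and the methylated alkoxide carbon becomes C8–OMe, so the design needs no Friedel–Crafts acylation, no demethylation and no controlled stereocentre.

Key step: step 5

Assumption: 3-hydroxy-4H-pyran-4-one (pyromeconic acid), dimethyl squarate and (2,5-dimethoxyphenyl)boronic acid are taken as purchasable starting materials.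

Step 1
Reactants: 1 3-hydroxy-4H-pyran-4-one (pyromeconic acid)
Product: 2 2-bromo-3-hydroxy-4H-pyran-4-one
Conditions: NBS (1.0 equiv), MeCN, 0 °C → rt, dark
Reagents that add atoms: N-bromosuccinimide O=C1CCC(=O)N1Br
Why: Electrophilic bromination of the enolic 3-hydroxy-4-pyranone at the enol β-carbon C2 (next to the hydroxyl-bearing carbon and the ring oxygen), the position at which kojic acid and related 3-hydroxy-4-pyranones are halogenated.

Step 2
Reactants: 2 2-bromo-3-hydroxy-4H-pyran-4-one
Product: 3 2-bromo-3-methoxy-4H-pyran-4-one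
Conditions: MeI, K2CO3, acetone, 45 °C
Reagents that add atoms: iodomethane CI
Why: Williamson O-methylation of the acidic enolic hydroxyl under weak, non-nucleophilic base, which should leave the vinylogous acyl bromide untouched.

Step 3
Reactants: 3 2-bromo-3-methoxy-4H-pyran-4-one; 4 (2,5-dimethoxyphenyl)boronic acid
Product: 5 2-(2,5-dimethoxyphenyl)-3-methoxy-4H-pyran-4-one
Conditions: Pd(OAc)2 (2 mol %), SPhos (4 mol %), K3PO4, toluene–H2O (10:1), 80 °C, argon
Reagents that add atoms: none
Why: Suzuki–Miyaura coupling, in which the C2–Br bond of the β-bromo enone adds readily to zerovalent palladium, the biaryl phosphine copes with the ortho-methoxy boronic acid and phosphate is mild enough for the pyranone ring.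

Step 4
Reactants: 5 2-(2,5-dimethoxyphenyl)-3-methoxy-4H-pyran-4-one; 6 dimethyl squarate (3,4-dimethoxycyclobut-3-ene-1,2-dione)
Product: 9 racemic 4-[6-(2,5-dimethoxyphenyl)-5-methoxy-4-oxo-4H-pyran-2-yl]-2,3,4-trimethoxycyclobut-2-en-1-one, via 6-lithiopyranone 7 (not isolated), via lithium alkoxide 8 (not isolated)
Conditions: LiTMP (from TMPH, n-BuLi; 1.05 equiv), THF, −78 °C, 5 added to the base; cannulated into 6 (1.1 equiv), THF, −78 °C; MeOTf (1.3 equiv), −78 → 0 °C; aq. NaHCO3
Reagents that add atoms: lithium 2,2,6,6-tetramethylpiperidide [Li+].CC1(C)CCCC(C)(C)[N-]1 (lithium of 7 and 8 only); methyl trifluoromethanesulfonate COS(=O)(=O)C(F)(F)F (O-methyl group on C4 of the cyclobutenone)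
Why: The hindered amide should remove the only hydrogen next to the ring oxygen (C6–H, the β-position of the vinylogous ester, as in the C2 lithiation of 3-substituted chromones and 1-alkyl-4-pyridones and the C6 lithiation of uracils), the α-alkoxyvinyllithium adds 1,2 to one carbonyl group of dimethyl squarate at −78 °C, and the tertiary lithium alkoxide is O-methylated by methyl triflate faster than the neutral pyranone carbonyl; the single stereocentre forms as a racemate and is erased in step 5.

Step 5
Reactants: 9 racemic 4-[6-(2,5-dimethoxyphenyl)-5-methoxy-4-oxo-4H-pyran-2-yl]-2,3,4-trimethoxycyclobut-2-en-1-one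
Product: 12 grantioidinin (2-(2,5-dimethoxyphenyl)-5-hydroxy-3,6,7,8-tetramethoxy-4H-chromen-4-one), via dienylketene 10 (not isolated), via cyclohexadienone tautomer 11 (not isolated)
Conditions: toluene (0.01 M, degassed), 110 °C, argon
Reagents that add atoms: none
Why: Heating opens the C1–C4 bond of the cyclobutenone by a conrotatory 4π-electrocyclic reaction in which the donor 4-methoxy group rotates outward, so the pyranonyl group ends cis to the ketene in 10; the ketene carbon then bonds to the nucleophilic pyranone C5 in a 6π-electrocyclisation (new bond C4a–C5) to give dienone 11, whose C4a–H lies between two carbonyl groups and enolises at once to the phenol. The closest known reaction type is the Moore rearrangement of squarate-derived 4-alkenyl- and 4-heteroaryl-4-alkoxycyclobutenones to highly oxygenated phenols, for example 4-(2-furyl) adducts to benzofuranols. Ring A is the only ring closed, as a six-membered carbocycle by a thermal disrotatory 6π-electrocyclisation, so it is a pericyclic closure and not an ionic one. No stereocentre remains: the quaternary centre of 9 is lost at ring opening and the C4a centre of 11 on enolisation. The oxygen pattern needs no selectivity, because the atom mapping fixes it (former carbonyl carbon to C5–OH peri to the C4 carbonyl, former C2 and C3 to C6–OMe and C7–OMe, former C4 to C8–OMe); the sense of rotation is secured by the 4-methoxy group and closure at C5 instead of at the ring oxygen by C5 being the only π-terminus within reach. High dilution and exclusion of air should keep the ketene from acylating the product and protect the 4-methoxyphenol unit, whose hydroxyl is in any case tied up in the hydrogen bond to the C4 carbonyl.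

**Compound list**
1 | 3-hydroxy-4H-pyran-4-one (pyromeconic acid) | O=c1ccocc1O | starting material
2 | 2-bromo-3-hydroxy-4H-pyran-4-one | O=c1ccoc(Br)c1O | intermediate
3 | 2-bromo-3-methoxy-4H-pyran-4-one | COc1c(Br)occc1=O | intermediate
4 | (2,5-dimethoxyphenyl)boronic acid | COc1ccc(OC)c(B(O)O)c1 | starting material
5 | 2-(2,5-dimethoxyphenyl)-3-methoxy-4H-pyran-4-one | COc1ccc(OC)c(-c2occc(=O)c2OC)c1 | intermediate
6 | dimethyl squarate (3,4-dimethoxycyclobut-3-ene-1,2-dione) | COC1=C(OC)C(=O)C1=O | starting material
7 | [6-(2,5-dimethoxyphenyl)-5-methoxy-4-oxo-4H-pyran-2-yl]lithium | [Li]c1cc(=O)c(OC)c(-c2cc(OC)ccc2OC)o1 | intermediate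
8 | lithium alkoxide of the squarate adduct (racemic) | [Li+].[O-]C1(c2cc(=O)c(OC)c(-c3cc(OC)ccc3OC)o2)C(OC)=C(OC)C1=O | intermediate
9 | racemic 4-[6-(2,5-dimethoxyphenyl)-5-methoxy-4-oxo-4H-pyran-2-yl]-2,3,4-trimethoxycyclobut-2-en-1-one | COC1=C(OC)C(OC)(c2cc(=O)c(OC)c(-c3cc(OC)ccc3OC)o2)C1=O | intermediate
10 | (3Z)-4-[6-(2,5-dimethoxyphenyl)-5-methoxy-4-oxo-4H-pyran-2-yl]-2,3,4-trimethoxybuta-1,3-dien-1-one (dienylketene) | O=C=C(OC)/C(OC)=C(/OC)c1cc(=O)c(OC)c(-c2cc(OC)ccc2OC)o1 | intermediate
11 | racemic 2-(2,5-dimethoxyphenyl)-3,6,7,8-tetramethoxy-4aH-chromene-4,5-dione (cyclohexadienone tautomer of 12) | COC1=C(OC)C(OC)=C2OC(c3cc(OC)ccc3OC)=C(OC)C(=O)C2C1=O | intermediate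
12 | grantioidinin, 2-(2,5-dimethoxyphenyl)-5-hydroxy-3,6,7,8-tetramethoxy-4H-chromen-4-one | COc1ccc(OC)c(-c2oc3c(OC)c(OC)c(OC)c(O)c3c(=O)c2OC)c1 | target

Total step count: 5. Longest linear sequence: 5 steps (1 → 2 → 3 → 5 → 9 → 12).

**Steps most likely to fail**

1. Step 4. The 6-lithiopyranone may add to pyranone not yet deprotonated before it reaches the squarate, deprotonation may be incomplete, or methyl triflate may alkylate the pyranone carbonyl. The fallback sets out from 5 and returns at 9, and replaces deprotonation by halogen–magnesium exchange. Zincation with TMPZnCl·LiCl (THF, 25 °C), which tolerates the carbonyl group, and iodolysis with I2 would give 2-(2,5-dimethoxyphenyl)-6-iodo-3-methoxy-4H-pyran-4-one F1. Exchange with iPrMgCl·LiCl at −78 °C, addition of the softer Grignard reagent to 6 and NH4Cl quench would give the tertiary alcohol F2. Purdie methylation (MeI, Ag2O, K2CO3, MeCN, rt) would then give 9.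

2. Step 5. Closure of the vinylketene on the cross-conjugated pyranone C5=C6 bond may be slow, so that the ketene is consumed by dimerisation or by acylating the product phenol. The fallback sets out from 6 and returns at 12, and builds ring A first on a plain enol ether, closing ring C last.
   - 1-Ethoxyvinyllithium F3 (ethyl vinyl ether, t-BuLi, THF, −78 → 0 °C) would add to 6 and the alkoxide would be trapped with MeOTf to give racemic 4-(1-ethoxyvinyl)-2,3,4-trimethoxycyclobut-2-en-1-one F4.
   - Thermolysis in toluene at 110 °C would give 5-ethoxy-2,3,4-trimethoxyphenol F5.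
   - Houben–Hoesch acylation at its only free ring position with methoxyacetonitrile (ZnCl2, HCl, Et2O; then H2O, heat) would give the ω-methoxy ketone F6.
   - Allan–Robinson condensation with 2,5-dimethoxybenzoic anhydride and sodium 2,5-dimethoxybenzoate (180 °C; then KOH, aq. EtOH) would give the 5-ethoxyflavone F7.
   - BCl3 (CH2Cl2, −78 → 0 °C) would remove the peri ethyl group, held in the chelate with the C4 carbonyl, to give 12.

3. Step 3. Aqueous base may open the bromopyranone ring (a vinylogous acyl bromide), and the electron-rich ortho-substituted boronic acid may protodeboronate. The fallback sets out from 3 and returns at 5, and uses a base-free Negishi coupling. (2,5-Dimethoxyphenyl)zinc chloride F8, from commercial 2,5-dimethoxyphenylmagnesium bromide and ZnCl2 in THF, would be coupled with 3 under Pd(PPh3)4 (THF, 50 °C) to give 5.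

**Further compounds**
F1 | step 4 | 2-(2,5-dimethoxyphenyl)-6-iodo-3-methoxy-4H-pyran-4-one | COc1ccc(OC)c(-c2oc(I)cc(=O)c2OC)c1
F2 | step 4 | racemic 4-[6-(2,5-dimethoxyphenyl)-5-methoxy-4-oxo-4H-pyran-2-yl]-4-hydroxy-2,3-dimethoxycyclobut-2-en-1-one | COC1=C(OC)C(O)(c2cc(=O)c(OC)c(-c3cc(OC)ccc3OC)o2)C1=O
F3 | step 5 | 1-ethoxyvinyllithium | [Li]C(=C)OCC
F4 | step 5 | racemic 4-(1-ethoxyvinyl)-2,3,4-trimethoxycyclobut-2-en-1-one | CCOC(=C)C1(OC)C(OC)=C(OC)C1=O
F5 | step 5 | 5-ethoxy-2,3,4-trimethoxyphenol | CCOc1cc(O)c(OC)c(OC)c1OC
F6 | step 5 | 1-(2-ethoxy-6-hydroxy-3,4,5-trimethoxyphenyl)-2-methoxyethan-1-one | CCOc1c(C(=O)COC)c(O)c(OC)c(OC)c1OC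
F7 | step 5 | 2-(2,5-dimethoxyphenyl)-5-ethoxy-3,6,7,8-tetramethoxy-4H-chromen-4-one | CCOc1c(OC)c(OC)c(OC)c2oc(-c3cc(OC)ccc3OC)c(OC)c(=O)c12
F8 | step 3 | (2,5-dimethoxyphenyl)zinc chloride | COc1ccc(OC)c([Zn]Cl)c1
A1 | direct plan | racemic methyl trans-3-(2,5-dimethoxyphenyl)oxirane-2-carboxylate (2S,3R drawn) | COC(=O)[C@H]1O[C@@H]1c1cc(OC)ccc1OC
A2 | direct plan | 2,3,4,5-tetramethoxyphenol | Oc1cc(OC)c(OC)c(OC)c1OC
A3 | direct plan | racemic erythro-3-(2,5-dimethoxyphenyl)-2-methoxy-3-(2,3,4,5-tetramethoxyphenoxy)propanoic acid (2S,3S drawn) | OC(=O)[C@@H](OC)[C@@H](Oc1cc(OC)c(OC)c(OC)c1OC)c1cc(OC)ccc1OC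
A4 | direct plan | racemic trans-2-(2,5-dimethoxyphenyl)-3,5,6,7,8-pentamethoxychroman-4-one (2S,3S drawn) | O=C1c2c(OC)c(OC)c(OC)c(OC)c2O[C@@H](c2cc(OC)ccc2OC)[C@@H]1OC
A5 | direct plan | 2-(2,5-dimethoxyphenyl)-3,5,6,7,8-pentamethoxy-4H-chromen-4-one | COc1ccc(OC)c(-c2oc3c(OC)c(OC)c(OC)c(OC)c3c(=O)c2OC)c1
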